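The reading that counts comes at 10 d, when each flask below is opened for Z; the earlier south-east run shows what such a flask does on the way there.

| flask | G | remark | time |
|---|---|---|---|
| south-east | 0.17 M | run made earlier |  |
| theta | 0.15 M |  | 10 d |
| zeta | 0.25 M |  | 10 d |
| gamma | 0.40 M |  | 10 d |
| delta | 0.50 M |  | 10 d |
| alpha | 0.80 M |  | 10 d |

south-east run (percent of the G charged)

| time / h | Z / % | G / % |
|---|---|---|
| 10.0 | 8.0 | 52.2 |
| 20.0 | 12.7 | 27.3 |
| 30.0 | 14.7 | 14.4 |
| 40.0 | 16.1 | 7.0 |
| 50.0 | 16.1 | 4.0 |

(each reading ± 0.3 percentage points)

- amount of Z at the end, in percent of the G charged for theta, zeta, gamma, delta, alpha, in this order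
- how the row runs (hardly changes / rises all the way / falls, then rises / falls all the way / rises, then falls)

- "hardly changes" means that all values lie within two and a half points (for a concentration: within two and a half percent of the largest)

Taken in slow motion, the south-east run has three stages. Early on, at 10.0 h, G stands at 52.2% and Z at 8.0%, so 16.7% of the G consumed has appeared as Z. In the middle, at 30.0 h, with G down to 14.4%, the same ratio reads 17.2%. Near the end, at 50.0 h, it reads 16.8%. This ratio, Z formed per G consumed, is the Z share, a selectivity; the last reading gives it best, with the most G consumed. With a scatter of 0.3 percentage points per reading, the three values do not separate, although G fell 13.1-fold between the first and last. Z formation therefore follows the same order in c_G as G loss.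

That loss reads as first order, with k = 0.0642 h⁻¹ and a half-life of 10.8 h. The time allowed, 10 d, is 22.2 such half-lives, so the consumption of G can be taken as finished. The Z share stays level over these readings, which gives no sign of Z decaying up to 50.0 h; that the same holds over the longer time allowed is an assumption of this reckoning. At 50.0 h, 79.9% of the charge is neither G nor Z, and it sits in unread forms. This reckoning therefore puts Z at 16.8% of the charge in each flask. The open point is alpha, whose charge is 4.71 times that of the south-east run.

The forecast gives 17.1% at each of the charges, so the row hardly changes: “The final yield then doesn't depend on the charge”. This reckoning lies 0.30 points lower, as it rests on the last reading.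

The flasks give 16.9%, 16.9%, 16.9%, 16.9% and 16.9%, and the row hardly changes.

    G → Z (k = 0.0110 h⁻¹)
    G → J (k = 0.0410 h⁻¹)
    J ⇌ E (K = 0.690, k = 0.00200 h⁻¹)
    J → D (k = 0.240 h⁻¹)
    G → D (k = 0.0130 h⁻¹)

In theta, the share 16.8% of 0.15 M is 0.0252 M of Z, and the flask holds 0.0253 M. The value hangs on the branching of G: of the two side paths, G → J has the larger effect on Z . Taking k2 out of the read k turns the share into 46.4%, and the simulated alpha run without that step ends at 45.7%.

The runs were computed for an exercise; the scatter is artificial.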